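**Retrosynthetic overview**
1. Target 17 comes from 16 by loss of four MOM groups. 16 comes from the racemic C3 allyl ester 15 by palladium-catalysed decarboxylative asymmetric protonation, which sets C3 as (R).
2. Ring C of 15 is cut at C2–C3 and O1–C8a. The two atoms between the cuts (C2, O1) are one molecule of formaldehyde, inserted between C3 of the open α-aryl β-keto ester 12 and the fluorine-bearing C8a of ring A (hydroxymethylation, then intramolecular SNAr, one flask).
3. Enabling feature: the C4 ketone lies between C3 and C4a. The same carbonyl group acidifies C3–H and, being ortho to C8a, makes C8a–F a vinylogous acyl fluoride. The other ring A oxygens (C5, C7) are meta to C8a and do not oppose the attack.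
4. 12 comes by aldol addition and oxidation from ring B ester 7 (from 1: bromination, MOM, Stille prenylation, one-carbon homologation) and ring A aldehyde 10 (from 8: formylation, MOM).
5. Ring order: rings A and B are bought as benzene rings. Ring C is the only ring made, in step 11.

Key step: step 11

Assumption: the (S)-configured PHOX ligand with Meldrum's acid is taken to deliver the (3R) product, by analogy with simpler 2'-alkoxyisoflavanones; if the opposite sense is found, the (R)-ligand is used and nothing else changes.
Numbering and abbreviation: isoflavanone numbering is used (O1, C2, C3, C4 = ketone, C4a, C5–C8, C8a; primed numbers for ring B). ArB = 4-methoxy-2,3-bis(methoxymethoxy)-5-(3-methylbut-2-en-1-yl)phenyl. The target is (3R).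

**Step 1**
Reactants: 1 2,3-dihydroxy-4-methoxybenzaldehyde
Product: 2 5-bromo-2,3-dihydroxy-4-methoxybenzaldehyde
Conditions: Br2, NaOAc, AcOH, rt
Reagents that add atoms: bromine, BrBr
Why: Electrophilic aromatic bromination should go to C5, which is para to the C2 hydroxyl, ortho to the methoxy group and meta to the aldehyde, whereas C6 is ortho to the deactivating aldehyde.

**Step 2**
Reactants: 2 5-bromo-2,3-dihydroxy-4-methoxybenzaldehyde
Product: 3 5-bromo-4-methoxy-2,3-bis(methoxymethoxy)benzaldehyde
Conditions: NaH, MOMCl, DMF, 0 °C to rt
Reagents that add atoms: chloromethyl methyl ether, COCCl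
Why: Williamson-type O-alkylation of both phenoxides, with NaH chosen because the C2 hydroxyl is hydrogen-bonded to the aldehyde and reacts sluggishly with amine bases.

**Step 3**
Reactants: 3 5-bromo-4-methoxy-2,3-bis(methoxymethoxy)benzaldehyde
Product: 4 4-methoxy-2,3-bis(methoxymethoxy)-5-(3-methylbut-2-en-1-yl)benzaldehyde
Conditions: Bu3SnCH2CH=CMe2, Pd(PPh3)4 (5 mol %), DMF, 100 °C
Reagents that add atoms: tributyl(3-methylbut-2-en-1-yl)stannane, CCCC[Sn](CCCC)(CCCC)CC=C(C)C
Why: Stille coupling of an aryl bromide with an allyl-type stannane should give the linear prenyl arene by transfer of the tin-bound CH2 terminus, and it tolerates aldehydes and acetals, as in the allylation of bromobenzaldehydes.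

**Step 4**
Reactants: 4 4-methoxy-2,3-bis(methoxymethoxy)-5-(3-methylbut-2-en-1-yl)benzaldehyde
Product: 5 2-ArB-acetonitrile
Conditions: TosMIC, KOt-Bu, DME, −50 °C; then MeOH, reflux
Reagents that add atoms: p-toluenesulfonylmethyl isocyanide (TosMIC), Cc1ccc(cc1)S(=O)(=O)C[N+]#[C-]
Why: van Leusen reductive cyanation in its low-temperature aldehyde variant, in which the TosMIC anion adds to the aldehyde and methanolysis expels sulfinate and formate to leave the one-carbon-longer nitrile, under base only, which MOM and prenyl groups tolerate.

**Step 5**
Reactants: 5 2-ArB-acetonitrile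
Product: 6 2-ArB-acetic acid
Conditions: KOH, EtOH–H2O, reflux; then aq. KHSO4 to pH 4, 0 °C
Reagents that add atoms: potassium hydroxide, [K+].[OH-]; water, O
Why: Alkaline nitrile hydrolysis leaves acetals, aryl ethers and the trisubstituted alkene untouched, and the brief cold acidification should leave the MOM groups in place.

**Step 6**
Reactants: 6 2-ArB-acetic acid
Product: 7 allyl 2-ArB-acetate
Conditions: allyl bromide, K2CO3, DMF, rt
Reagents that add atoms: allyl bromide, C=CCBr
Why: SN2 O-alkylation of the carboxylate installs the allyl ester, which later serves as the temporary activating group at C3 and as the handle for palladium.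

**Step 7**
Reactants: 8 5-fluororesorcinol
Product: 9 2-fluoro-4,6-dihydroxybenzaldehyde
Conditions: POCl3, DMF, MeCN, −15 °C to rt; then H2O, 50 °C
Reagents that add atoms: N,N-dimethylformamide, CN(C)C=O; water, O
Why: Vilsmeier–Haack formylation of a resorcinol goes ortho to one hydroxyl and para to the other (here also ortho to the small fluorine) and not to the crowded position between the hydroxyls, as with orcinol.

**Step 8**
Reactants: 9 2-fluoro-4,6-dihydroxybenzaldehyde
Product: 10 2-fluoro-4,6-bis(methoxymethoxy)benzaldehyde
Conditions: NaH, MOMCl, DMF, 0 °C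
Reagents that add atoms: chloromethyl methyl ether, COCCl
Why: Williamson-type O-alkylation of both phenoxides at 0 °C, a temperature at which these stabilised phenoxides should not attack the aryl fluoride.

**Step 9**
Reactants: 7 allyl 2-ArB-acetate; 10 2-fluoro-4,6-bis(methoxymethoxy)benzaldehyde
Product: 11 allyl 2-ArB-3-[2-fluoro-4,6-bis(methoxymethoxy)phenyl]-3-hydroxypropanoate (racemic mixture of diastereomers)
Conditions: LiN(SiMe3)2, THF, −78 °C; then 10; AcOH quench at −78 °C
Reagents that add atoms: none
Why: Aldol addition of the lithium ester enolate at −78 °C, cold enough to suppress ester enolate Claisen rearrangement and retro-aldol cleavage; the two new stereocentres (C3, C4) form without control and need none, since C4 is oxidised in step 10 and C3 is rebuilt in step 12.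

**Step 10**
Reactants: 11 allyl 2-ArB-3-[2-fluoro-4,6-bis(methoxymethoxy)phenyl]-3-hydroxypropanoate
Product: 12 allyl 2-ArB-3-[2-fluoro-4,6-bis(methoxymethoxy)phenyl]-3-oxopropanoate (racemic)
Conditions: Dess–Martin periodinane, CH2Cl2, 0 °C to rt
Reagents that add atoms: none
Why: Dess–Martin oxidation of the benzylic carbinol under neutral to weakly acidic conditions spares the MOM acetals, both alkenes and the aryl fluoride.

**Step 11**
Reactants: 12 allyl 2-ArB-3-[2-fluoro-4,6-bis(methoxymethoxy)phenyl]-3-oxopropanoate; 13 formaldehyde (charged as paraformaldehyde)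
Product: 15 allyl 3-ArB-5,7-bis(methoxymethoxy)-4-oxochromane-3-carboxylate (racemic), via hydroxymethyl keto ester 14 (not isolated)
Conditions: (CH2O)n, Cs2CO3, 4 Å molecular sieves, DMF, rt then 50 °C
Reagents that add atoms: none
Why: Proposed new method: Cs2CO3 removes the doubly activated C3–H of 12, the enolate adds through carbon to formaldehyde (C2–C3), and the alkoxide of 14 attacks the fluorine-bearing C8a, forms a Meisenheimer adduct whose charge runs over C4a into the C4 carbonyl group, and expels fluoride (O1–C8a), so that formaldehyde serves first as carbon electrophile and then as oxygen nucleophile in a formal (4+2) annulation. The closest known reaction types are the base-mediated hydroxymethylation of β-keto esters, the SNAr closure of 2-fluorophenyl β-hydroxy ketones to chroman-4-ones, domino aldol/SNAr annulations of 2-fluoroaryl carbonyl compounds, and the cycloaracylation route to 4-quinolones, in which a one-carbon unit fixed to a 2-fluorobenzoylacetate carries the heteroatom onto the ring. Ring C closes by 6-endo-trig addition–elimination along the vinylogous acyl fluoride C8a=C4a–C4=O, and the closure itself turns the C4 carbonyl group into the plane of ring A, where it can accept the charge. The quaternary C3 forms as a racemate on purpose: no element controls it and none is needed, because step 12 erases this centre and rebuilds it. The step needs closure by the alkoxide and not by the ester enolate oxygen (which would lead to a 2-allyloxyisoflavone), carbon and not oxygen attack on formaldehyde, and loss of fluoride and not of the C5 OMOM group; excess formaldehyde keeps the free enolate scarce, all formaldehyde adducts are reversible so that only the irreversible SNAr of the C-adduct drains them, and fluoride is by far the better leaving group in SNAr. The temporary ester leaves C3 without hydrogen after the first bond, which rules out dehydration to the enone, a second hydroxymethylation and epimerisation, and the C5 and C7 oxygens are meta to C8a and so do not push electrons onto the carbons that bear the charge.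

**Step 12**
Reactants: 15 allyl 3-ArB-5,7-bis(methoxymethoxy)-4-oxochromane-3-carboxylate
Product: 16 (3R)-3-ArB-5,7-bis(methoxymethoxy)chroman-4-one
Conditions: Pd2(dba)3 (5 mol %), (S)-(CF3)3-t-BuPHOX (12.5 mol %), Meldrum's acid (2.5 equiv), THF, 5 °C to rt
Reagents that add atoms: none
Why: Palladium-catalysed decarboxylative asymmetric protonation, known for allyl 3-aryl-4-oxochromane-3-carboxylates: zerovalent palladium ionises the allyl ester, CO2 is lost, and the enolate held in the chiral pocket of the PHOX–palladium complex is protonated on one face by Meldrum's acid, which sets (3R), keeps the medium acidic and takes up the allyl group as its anion.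

**Step 13**
Reactants: 16 (3R)-3-ArB-5,7-bis(methoxymethoxy)chroman-4-one
Product: 17 (3R)-3-[2,3-dihydroxy-4-methoxy-5-(3-methylbut-2-en-1-yl)phenyl]-5,7-dihydroxychroman-4-one (target)
Conditions: HCl (0.5 M), MeOH–CH2Cl2, 0 °C to rt
Reagents that add atoms: none
Why: Acid-catalysed transacetalisation with methanol removes the four phenolic MOM acetals; C3 should hold because isoflavanones lose configuration mainly through the enolate, which dilute acid at or below rt does not form, and the prenyl group has no ortho hydroxyl to cyclise onto.

**Compound list**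
1 | 2,3-dihydroxy-4-methoxybenzaldehyde | COc1ccc(C=O)c(O)c1O | starting material
2 | 5-bromo-2,3-dihydroxy-4-methoxybenzaldehyde | COc1c(Br)cc(C=O)c(O)c1O | intermediate
3 | 5-bromo-4-methoxy-2,3-bis(methoxymethoxy)benzaldehyde | COCOc1c(C=O)cc(Br)c(OC)c1OCOC | intermediate
4 | 4-methoxy-2,3-bis(methoxymethoxy)-5-(3-methylbut-2-en-1-yl)benzaldehyde | COCOc1c(C=O)cc(CC=C(C)C)c(OC)c1OCOC | intermediate
5 | 2-[4-methoxy-2,3-bis(methoxymethoxy)-5-(3-methylbut-2-en-1-yl)phenyl]acetonitrile | COCOc1c(CC#N)cc(CC=C(C)C)c(OC)c1OCOC | intermediate
6 | 2-[4-methoxy-2,3-bis(methoxymethoxy)-5-(3-methylbut-2-en-1-yl)phenyl]acetic acid | COCOc1c(CC(=O)O)cc(CC=C(C)C)c(OC)c1OCOC | intermediate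
7 | allyl 2-[4-methoxy-2,3-bis(methoxymethoxy)-5-(3-methylbut-2-en-1-yl)phenyl]acetate | C=CCOC(=O)Cc1cc(CC=C(C)C)c(OC)c(OCOC)c1OCOC | intermediate
8 | 5-fluororesorcinol (5-fluorobenzene-1,3-diol) | Oc1cc(O)cc(F)c1 | starting material
9 | 2-fluoro-4,6-dihydroxybenzaldehyde | O=Cc1c(O)cc(O)cc1F | intermediate
10 | 2-fluoro-4,6-bis(methoxymethoxy)benzaldehyde | COCOc1cc(F)c(C=O)c(OCOC)c1 | intermediate
11 | allyl 2-ArB-3-[2-fluoro-4,6-bis(methoxymethoxy)phenyl]-3-hydroxypropanoate, racemic mixture of diastereomers | C=CCOC(=O)C(C(O)c1c(F)cc(OCOC)cc1OCOC)c1cc(CC=C(C)C)c(OC)c(OCOC)c1OCOC | intermediate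
12 | allyl 2-ArB-3-[2-fluoro-4,6-bis(methoxymethoxy)phenyl]-3-oxopropanoate, racemic | C=CCOC(=O)C(C(=O)c1c(F)cc(OCOC)cc1OCOC)c1cc(CC=C(C)C)c(OC)c(OCOC)c1OCOC | intermediate
13 | formaldehyde (charged as paraformaldehyde) | C=O | starting material
14 | allyl 2-ArB-2-(hydroxymethyl)-3-[2-fluoro-4,6-bis(methoxymethoxy)phenyl]-3-oxopropanoate, racemic, not isolated | C=CCOC(=O)C(CO)(C(=O)c1c(F)cc(OCOC)cc1OCOC)c1cc(CC=C(C)C)c(OC)c(OCOC)c1OCOC | intermediate
15 | allyl 3-ArB-5,7-bis(methoxymethoxy)-4-oxochromane-3-carboxylate, racemic | C=CCOC(=O)C1(COc2cc(OCOC)cc(OCOC)c2C1=O)c1cc(CC=C(C)C)c(OC)c(OCOC)c1OCOC | intermediate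
16 | (3R)-3-ArB-5,7-bis(methoxymethoxy)chroman-4-one | COc1c(CC=C(C)C)cc([C@@H]2COc3cc(OCOC)cc(OCOC)c3C2=O)c(OCOC)c1OCOC | intermediate
17 | (3R)-3-[2,3-dihydroxy-4-methoxy-5-(3-methylbut-2-en-1-yl)phenyl]-5,7-dihydroxychroman-4-one | COc1c(CC=C(C)C)cc([C@@H]2COc3cc(O)cc(O)c3C2=O)c(O)c1O | target

**Step count**
Total step count: 13. Longest linear sequence: 11 (steps 1–6, then 9–13).

**Steps most likely to fail**

1. Step 11 (proposed new method).
   - Risk: retro-aldol loss of formaldehyde may outrun ring closure at the temperature the SNAr needs. The ester enolate oxygen may close onto C8a. The non-enolisable β-keto ester may suffer retro-Claisen cleavage by adventitious hydroxide.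
   - Fallback (known chemistry; the domino is split and the closure is run without stoichiometric base): setting out from 12, 37 % aqueous formaldehyde with catalytic KHCO3 in THF at rt gives 14, which is now isolated. Me3SiCl and imidazole in CH2Cl2 convert it into the trimethylsilyl ether F1. Catalytic CsF in DMF then starts a fluoride-chain SNAr of the silyl ether. Each closure releases the fluoride that desilylates the next molecule, so only a trace of free alkoxide is ever present. This comes back to the route at 15.

2. Step 12.
   - Risk: poor facial selectivity of the protonation, caused by the C5 OMOM group next to the enolate oxygen and by the crowded ring B. An unexpected sense of induction and competing C-allylation of the enolate are also possible.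
   - Fallback: setting out from 15, Pd(PPh3)4 and morpholine in THF (achiral deallylation–decarboxylation) give the racemic isoflavanone F2. Asymmetric transfer hydrogenation under dynamic kinetic resolution follows, with RuCl(p-cymene)[(R,R)-TsDPEN] in HCO2H/Et3N, a reaction type known for isoflavanones. Et3N racemises C3 while the catalyst reduces one enantiomer, which should give the cis-(3R,4R)-isoflavan-4-ol F3. Base-free Dess–Martin oxidation restores the ketone with C3 intact and comes back to the route at 16.

3. Step 13.
   - Risk: acid-induced enolisation with erosion of configuration at C3, cyclodehydration of the freed C2' hydroxyl onto C4, and acid addition to the prenyl alkene, all during the time the slowest MOM group needs.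
   - Fallback (the protecting groups are exchanged while C3 is still quaternary): setting out from 15, Et3SiOTf and 2,2'-bipyridyl in MeCN convert the aryl MOM ethers directly into aryl silyl ethers. No free phenol appears that could lactonise onto the allyl ester, and the product is the tetrakis(triethylsilyl) ether F4. The conditions of step 12 then give the (3R)-tetrakis(triethylsilyl) isoflavanone F5. HF·pyridine buffered with pyridine in THF at 0 °C removes the silyl groups and comes back to the route at 17.

**Further compounds**
F1 | step 11 | trimethylsilyl ether of 14 (racemic) | C=CCOC(=O)C(CO[Si](C)(C)C)(C(=O)c1c(F)cc(OCOC)cc1OCOC)c1cc(CC=C(C)C)c(OC)c(OCOC)c1OCOC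
F2 | step 12 | racemic isoflavanone, 3-ArB-5,7-bis(methoxymethoxy)chroman-4-one | COc1c(CC=C(C)C)cc(C2COc3cc(OCOC)cc(OCOC)c3C2=O)c(OCOC)c1OCOC
F3 | step 12 | cis-(3R,4R)-isoflavan-4-ol, (3R,4R)-3-ArB-5,7-bis(methoxymethoxy)chroman-4-ol | COc1c(CC=C(C)C)cc([C@@H]2COc3cc(OCOC)cc(OCOC)c3[C@@H]2O)c(OCOC)c1OCOC
F4 | step 13 | tetrakis(triethylsilyl) ether, allyl 3-aryl-4-oxochromane-3-carboxylate (racemic) | C=CCOC(=O)C1(COc2cc(O[Si](CC)(CC)CC)cc(O[Si](CC)(CC)CC)c2C1=O)c1cc(CC=C(C)C)c(OC)c(O[Si](CC)(CC)CC)c1O[Si](CC)(CC)CC
F5 | step 13 | (3R)-tetrakis(triethylsilyl) isoflavanone | COc1c(CC=C(C)C)cc([C@@H]2COc3cc(O[Si](CC)(CC)CC)cc(O[Si](CC)(CC)CC)c3C2=O)c(O[Si](CC)(CC)CC)c1O[Si](CC)(CC)CC
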